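In delta the left-handed substrate falls far faster than the right-handed, to 4.4% against 47.1% at 5.00 d. The flask asked about is delta, continued.

| setting | delta | gamma | flask |
|---|---|---|---|
| left-handed substrate | 20 mM | 20 mM | 20 mM |
| right-handed substrate | 20 mM | 20 mM | 20 mM |
| partner | 40 mM | 27 mM | 40.0 mM |
| protic impurity | 1 mM | 1 mM | 1.00 mM |
| free catalyst | 0.50 mM | 0.50 mM | 0.50 mM |
| stray impurity | 0.27 mM | 0.27 mM | 0.27 mM |
| remark | the very flask that is asked about, followed so far | run made earlier |  |
| time |  |  | 10 d |

- delta (time / d: right-handed substrate / %, left-handed substrate / %): 0.417: 49.2, 35.3; 1.25: 48.6, 20.1; 2.50: 47.7, 10.1; 4.00: 47.4, 6.9; 5.00: 47.1, 4.4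
- gamma (time / d: right-handed substrate / %, left-handed substrate / %): 1.25: 47.2, 26.6; 3.00: 48.0, 17.2; 4.00: 46.5, 10.9; 6.00: 48.3, 7.7; 8.00: 47.7, 6.3

(standard deviation of a reading: 1 percentage point)

- free catalyst is single-handed; left-handed substrate and right-handed substrate are mirror images of each other, charged as a racemate, each of them at the stated concentration

- whether the excess of right-handed substrate over left-handed substrate among what is left of the two reaches 80% by 10 d (no / yes)
- the highest excess of right-handed substrate over left-handed substrate among what is left of the two up to 10 d

*How do you compare the two hands?* By the fraction left, not the fraction made. If each hand is used in proportion to its own amount, with the same partner and the same catalyst, the logarithms of the two fractions left keep a fixed ratio, however the clock runs. The 5.00 d readings of delta give 40.7. This ratio, the log of the fraction of left-handed substrate left over the log of the fraction of right-handed substrate left, is the selectivity factor.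

*What must be left for the wanted excess?* Right-handed must stand 9.00 times above left-handed. With the factor, that means left-handed down to 10.5% of its own charge, or 5.25% of both together.

*But right-handed has lost 2.9 percentage points with a scatter of 1 point. Isn't your factor poor?* As a reading, yes. But it enters that mark as one over itself, 0.0246, set beside one, so the mark hardly moves.

*So?* Delta reads 4.4% at 5.00 d, below the mark by 0.85 points, with a scatter of 1 point, and the flask has until 10 d, so my answer is yes, though with that scatter the readings do not place the moment of passing.

The forecast says yes, with a top of 95%, “rising monotonically and highest at 10 d”.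

The flask gives yes, with a top of 97.9%, and reaches the wanted excess at 3.95 d.

    free catalyst + stray impurity → spent catalyst (k = 0.550 M⁻¹ s⁻¹)
    left-handed product ⇌ right-handed product (k = 2.10 × 10⁻⁵ s⁻¹)
    partner + free catalyst + right-handed substrate → free catalyst + right-handed product (k = 0.0240 M⁻² s⁻¹)
    partner + protic impurity → quenched reagent (k = 0.00990 M⁻¹ s⁻¹)
    partner + free catalyst + left-handed substrate → free catalyst + left-handed product (k = 1.10 M⁻² s⁻¹)

At 10.0 d the flask keeps 0.94% of its left-handed charge and 90% of its right-handed charge. Put that left-handed remainder into the factor 40.7, and right-handed comes to 89.2%, an excess of 97.9%. Gamma, charged with 27 mM of partner, reads 6.3% left-handed at 8.00 d. From that reading the same factor gives right-handed 47.5% and an excess of 76.6%, while gamma's two readings give 76.7%.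

Readings and results stem from a simulated flask on assumed constants; scatter was added.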